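## Analysis of the target

Target 30 is a daucane (carotane) sesquiterpenoid. A cyclopentane (C1–C5) is trans-fused along C1–C5 to a cycloheptane (C1, C5–C10); C15 is the angular methyl on quaternary C1 and C14 is the exocyclic carbon of a spiro-oxirane on C8. C4 is an isopropyl carbinol, C6 carries the 3-methylbutanoate, and C9/C10 carry a cis-diol. There are seven stereocentres (C1, C4, C5, C6, C8, C9, C10). The C15 methyl and the C4 hydroxyl lie on one face; H5, the isopropyl group, the C6 ester oxygen, both diol oxygens and the epoxide oxygen lie on the other. The spiro-epoxide next to a free cis-diol is sensitive to acid and to base (Payne-type migration), the tertiary alcohol can eliminate, and the ester sits β to C8, so the epoxide has to be made last under neutral conditions. The difficulty is the quaternary C1 at a trans 5–7 fusion, surrounded by a seven-membered ring in which every carbon except C7 is functionalised. The strategy rests on one feature: C1 is bonded to both C5 and C10, and C5 bears only hydrogen next to the oxygenated C4. That is the pattern left when, in a spiro[4.5]dec-6-ene, the alkenyl carbon moves from the spiro atom (C5) to a cationic neighbour (C1). The six-membered ring then becomes the seven-membered ring, the alkene ends at C9=C10 where the diol is needed, and the C4 oxygen can quench the C5 cation by a hydride shift.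

## Retrosynthetic reasoning

**30 ⇒ 29.** The two C–O bonds of the oxirane are cut first. The epoxy diol is the most fragile part, and the free allylic C9 hydroxyl of 29 can steer the oxygen to the face it occupies, which is the face the target requires.

**29 ⇒ 28 ⇒ 26.** The diol is masked as the acetonide 28, and the C8=C14 bond is cut back to the C8 ketone of 26. A ketone at C8 is what the earlier steps need (it activates C6 through C7), and a non-basic methylenation spares the β-acyloxy group.

**26 ⇒ 24 + 25.** The ester C–O bond is cut. Acylation of the only secondary hydroxyl of 24 with acid chloride 25 needs no protecting group, because the tertiary C4 hydroxyl is inert.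

**24 ⇒ 21 (+ 22) ⇒ 18.** The C6–O bond is traced to a C6–B bond made by conjugate addition of boron from 22 to the C6=C7–C8=O enone 21, which comes from ketone 18 by desaturation. C6 is reached from the C8 carbonyl and not from the C4 carbonyl on purpose: activation from C4 would pass through a C5=C6 enone and erase the C5 configuration, whereas the C8 route leaves C5 untouched and only has to choose a face at C6.

**18 ⇒ 16 ⇒ 15 ⇒ 14.** The acetonide is removed (reagent 17 in the forward sense). The two C–O bonds at C9 and C10 are cut back to the enone alkene of 15; one cis-dihydroxylation sets both centres, steered by C15 on the neighbouring quaternary carbon. The C8 carbonyl is cut back to the allylic methylene of 14; C8 is the only allylic position that bears hydrogen, because the other allylic carbon is quaternary C1.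

**14 ⇒ 12 + 13.** The C4–isopropyl bond is cut. Addition of the isopropyl nucleophile 13 to the trans-fused cyclopentanone 12 should occur on the face away from the axial C15 methyl, which places the hydroxyl cis to C15.

**12 ⇒ 11 (key disconnection).** In 12 the bond C1–C10 is cut and C10 is reconnected to C5; the C4 carbonyl becomes a silyloxy-bearing CH and C1 a tertiary carbinol. This gives the spiro carbinol 11. Forward, the reaction has to ionise C1, move the alkenyl carbon from C5 to C1 and end the cation at C5 by hydride transfer from C4. One operation then forms the seven-membered ring, the quaternary centre and the trans ring fusion.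

**11 ⇒ 9 + 10; 9 ⇒ 7 + 8; 7 ⇒ 6.** The methyl–C1 bond is cut (10), the silyl ether is removed (8), and the carbinol is traced to one of the two enantiotopic carbonyls of the spiro enedione 6. A single desymmetrising reduction creates the carbinol centre and, by its choice of carbonyl, the spiro centre.

**6 ⇒ 3 + 4; 3 ⇒ 1 + 2.** The two acyl–C5 bonds are cut together. Geminal acylation of the acetal 3 with 4 turns the carbonyl carbon of 1 into the spiro atom and leaves its alkene next to it, which is exactly the alkenyl arm the key step needs. Acetal 3 comes from 1 and 2.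

## Alternatives that were turned down

**Alternative 1:** The cyclopentane would be closed last between C4 and C5. The open-chain bromo keto ester A1 already holds quaternary C1 (methyl and propenyl), the isopropyl ketone (C4) and a bromine on the carbon next to the ester (C5; the ester carbon is the future C6). SmI2 would turn the C–Br bond into a samarium enolate that adds to the ketone, giving the hydroxy ester A2.
- For: the reaction type is well established and mild. It creates the isopropyl carbinol in the ring-forming step (the chosen route needs a separate organocerium addition), and C6 arrives at a useful oxidation level. On precedent for the key step and on C4 it is stronger than the chosen strategy.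
- Against: the quaternary centre C1 must be made beforehand in an acyclic chain, which needs its own asymmetric step. The seven-membered ring is not touched at all: C7 and C14 are missing, the propenyl methyl (C8) has to be functionalised, and a medium ring still has to be closed. The C4/C5/C1 relationship rests on a chelated transition state next to a quaternary carbon, and the β-hydroxy ester can undergo retro-aldol cleavage.
- Comparison: the chosen strategy offers both rings, C1 and the trans fusion in one step from a five-step precursor, with the alkene already at C9=C10. That outweighs the less certain key step.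

**Alternative 2:** C1–C5 and C1–C10 would be formed together from the diazo ketone A3, tethered to a 2,4-dimethoxyphenyl ring. A carbenoid made with Cu(MeCN)4PF6 (monovalent copper) and a chiral bis(oxazoline) would add across the ipso–ortho bond, and the norcaradiene would open to the cycloheptatriene A4.
- For: the intramolecular Büchner reaction is known and catalytic-asymmetric. It forms both rings at C1 in one step from a cheap arene and brings oxygen to C6 and C8 as enol ethers. On convergence and on early oxygenation of C6/C8 it is stronger than the chosen route.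
- Against: a carbenoid with an α-methyl group is prone to 1,2-hydride shift to an enone. The ketone ends at C2, which is a methylene in the target, while C4 is left bare, so a carbonyl has to be removed and another introduced. C5 is sp2 in A4, so the trans fusion must be set later by reducing a tetrasubstituted enol ether. Three ring double bonds must be told apart, and the carbenoid must choose between two ortho positions.
- Comparison: the chosen strategy delivers the ketone at C4 where the isopropyl carbinol goes, sets H5 trans to C15 in the key step and leaves a single alkene to work with.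

**Alternative 3:** C1–C15 and C5–C6 would be formed in one pot. Cu(OTf)2 with a chiral phosphoramidite would transfer methyl from AlMe3 to the silyloxymethyl enone A5, and the aluminium enolate would be trapped by the aldehyde A6 to give the aldol adduct A7.
- For: three centres (C1, C5, C6) come from one catalytic operation. The C6 oxygen, C8 and C14 are present from the start, and the ketone is at C4. For the C6 oxygen this is stronger in step economy than the chosen route, which spends a desaturation and a borylation–oxidation on it.
- Against: the seven-membered ring is still open and C9 is missing, so a homologation and a medium-ring closure onto the vinyl iodide are needed. C9 and C10 would be set by two separate carbonyl additions without a common controlling element. The aldol configuration at C6 is not secured, and the β-hydroxy ketone is prone to retro-aldol cleavage during the later addition at C4.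
- Comparison: the chosen strategy forms the seven-membered ring by ring enlargement, not by cyclisation, and sets the 9,10-diol in one cis-dihydroxylation steered by C15.

Key step: step 6

## Route

Remark: fused compounds are named on the bicyclo[5.3.0]decane skeleton with daucane locants (C1 quaternary, C2–C5 cyclopentane, C6–C10 cycloheptane, C14 on C8, C15 on C1). Spiro compounds carry spiro[4.5]decane locants, whose C1, C4, C5, C6 and C10 are daucane C1, C4, C5, C10 and C6. Stereodescriptors were derived from the SMILES strings, which are authoritative.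

Step 1
Reactants: 1 cyclohex-2-en-1-one; 2 1,2-bis(trimethylsilyloxy)ethane
Product: 3 1,4-dioxaspiro[4.5]dec-6-ene
Conditions: TMSOTf (2 mol %), CH2Cl2, −78 °C; pyridine quench
Reagents that add atoms: 1,2-bis(trimethylsilyloxy)ethane, C[Si](C)(C)OCCO[Si](C)(C)C
Why: Noyori acetalisation under aprotic conditions at low temperature; the oxocarbenium ion is captured faster than it can lose a γ-proton, so the alkene should stay next to the acetal carbon.

Step 2
Reactants: 3 1,4-dioxaspiro[4.5]dec-6-ene; 4 1,2-bis(trimethylsilyloxy)cyclobutene
Product: 6 spiro[4.5]dec-6-ene-1,4-dione, via cyclobutanone aldol adduct 5 (not isolated)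
Conditions: BF3·OEt2 (10 equiv), CH2Cl2, −78 °C → 23 °C
Reagents that add atoms: 1,2-bis(trimethylsilyloxy)cyclobutene, C[Si](C)(C)OC1=C(O[Si](C)(C)C)CC1
Why: Geminal acylation: a Mukaiyama-type aldol at the acetal carbon gives 5, and a pinacol-type 1,2-acyl shift onto the allylic cation enlarges the cyclobutanone to the cyclopentane-1,3-dione. The acyl group can only move to the carbon it is attached to, so the alkene should remain at C6=C7 next to the new spiro atom; competing attack at the far allyl terminus is the side reaction to watch. No stereocentre is formed.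

Step 3
Reactants: 6 spiro[4.5]dec-6-ene-1,4-dione
Product: 7 (4S,5R)-4-hydroxyspiro[4.5]dec-6-en-1-one
Conditions: (R)-2-methyl-CBS-oxazaborolidine (20 mol %), catecholborane (1.1 equiv), toluene, −78 °C; MeOH, pH 7 buffer
Reagents that add atoms: none
Why: Desymmetrising CBS reduction of a 2,2-disubstituted cyclopentane-1,3-dione; catecholborane is used because it does not hydroborate the alkene at −78 °C. The catalyst fixes the (S) carbinol (large group = spiro carbon), and hydride should enter on the ring face flanked by the flat alkenyl CH and not by the CH2 arm. Together these choices select one carbonyl and so define the (R) spiro centre, with H4 on the side of the alkenyl arm.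

Step 4
Reactants: 7 (4S,5R)-4-hydroxyspiro[4.5]dec-6-en-1-one; 8 tert-butyldimethylsilyl trifluoromethanesulfonate
Product: 9 (4S,5R)-4-(tert-butyldimethylsilyloxy)spiro[4.5]dec-6-en-1-one
Conditions: 2,6-lutidine, CH2Cl2, −78 → 0 °C
Reagents that add atoms: tert-butyldimethylsilyl trifluoromethanesulfonate, CC(C)(C)[Si](C)(C)OS(=O)(=O)C(F)(F)F
Why: Silylation of a hindered secondary alcohol with the silyl triflate and a non-nucleophilic base, which should avoid retro-aldol opening of the β-hydroxy ketone; no stereocentre is touched.

Step 5
Reactants: 9 (4S,5R)-4-(tert-butyldimethylsilyloxy)spiro[4.5]dec-6-en-1-one; 10 methylmagnesium bromide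
Product: 11 (1R,4S,5R)-4-(tert-butyldimethylsilyloxy)-1-methylspiro[4.5]dec-6-en-1-ol
Conditions: CeCl3 (anhydrous, 1.5 equiv), THF, −78 °C
Reagents that add atoms: methylmagnesium bromide, C[Mg]Br
Why: Organocerium addition to a hindered, enolisable ketone. Methyl should enter over the alkenyl arm and away from the silyloxy group, which places the tertiary hydroxyl anti to the alkenyl carbon, the alignment the next step uses; the other C1 epimer would ionise to the same cation.

Step 6
Reactants: 11 (1R,4S,5R)-4-(tert-butyldimethylsilyloxy)-1-methylspiro[4.5]dec-6-en-1-ol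
Product: 12 (1R,5R)-1-methylbicyclo[5.3.0]dec-9-en-4-one (trans-fused)
Conditions: BF3·OEt2 (1.5 equiv), 2,6-di-tert-butyl-4-methylpyridine (0.2 equiv), CH2Cl2, −78 → −20 °C; aq. NaHCO3
Reagents that add atoms: none
Why: Proposed new method: BF3 activates the tertiary C1 hydroxyl, and ionisation is assisted by the C9=C10 π bond, whose p orbital at C10 is held by the spiro junction so that it points at C1 from the face opposite the leaving group; the bridged cyclopropylcarbinyl-type cation opens at C5–C10, so C10 ends on C1 and the cyclohexene becomes the cycloheptene, and the tertiary C5 cation is quenched by a suprafacial 1,2-hydride shift from C4 to a silyloxycarbenium ion that loses silicon to give the C4 ketone. The closest known reaction types are the acid-promoted Wagner–Meerwein ring enlargement of acorane-type spiro cations to the carotane skeleton and the semipinacol rearrangement that ends at an oxygen-bearing carbon; their combination in one cascade on a silyloxy spiro carbinol is not established. The seven-membered ring is not closed end to end but arises by ring enlargement through a 1,2-shift with a three-centre bridged transition state, and the cyclopentane is untouched. C1 is set by the spiro centre of 11, because C10 moves across the face it already occupies and the methyl group is pushed to the other face. C5 is set by the C4 hydrogen, which lies on the same face as C10 and is delivered suprafacially, so H5 ends trans to C15. The step needs migration of the alkenyl arm and not of the saturated arm C6, whose shift would leave an allyl cation; the anti-periplanar placement of C5–C10 to the C1–O bond and π participation, which the C5–C6 σ bond cannot offer, should secure this. It also needs the hydride shift to outrun proton loss, which the oxygen lone-pair stabilisation of the developing silyloxycarbenium ion and the low temperature favour.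

Step 7
Reactants: 12 (1R,5R)-1-methylbicyclo[5.3.0]dec-9-en-4-one; 13 isopropylmagnesium chloride
Product: 14 (1R,4R,5R)-4-isopropyl-1-methylbicyclo[5.3.0]dec-9-en-4-ol
Conditions: CeCl3 (anhydrous, 2 equiv), THF, −78 → 0 °C
Reagents that add atoms: isopropylmagnesium chloride, CC(C)[Mg]Cl
Why: Organocerium addition suppresses enolisation at C5 and β-hydride reduction. The nucleophile should attack the trans-fused cyclopentanone on the face of H5, away from the axial C15 methyl (1,3 to C4), giving isopropyl cis to H5 and hydroxyl cis to C15.

Step 8
Reactants: 14 (1R,4R,5R)-4-isopropyl-1-methylbicyclo[5.3.0]dec-9-en-4-ol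
Product: 15 (1R,4R,5R)-4-hydroxy-4-isopropyl-1-methylbicyclo[5.3.0]dec-9-en-8-one
Conditions: Rh2(cap)4 (cap = caprolactamate, 1 mol %), tBuOOH (5 equiv), K2CO3, CH2Cl2, 23 °C
Reagents that add atoms: tert-butyl hydroperoxide, CC(C)(C)OO
Why: Radical allylic oxidation to the enone. C8 is the only allylic carbon with hydrogen (the other is quaternary C1), and the allyl radical should be trapped at the unhindered C8 terminus; the tertiary alcohol is inert.

Step 9
Reactants: 15 (1R,4R,5R)-4-hydroxy-4-isopropyl-1-methylbicyclo[5.3.0]dec-9-en-8-one
Product: 16 (1S,4R,5R,9S,10S)-4,9,10-trihydroxy-4-isopropyl-1-methylbicyclo[5.3.0]decan-8-one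
Conditions: K2OsO2(OH)4 (5 mol %), NMO (1.5 equiv), citric acid (1 equiv), tBuOH/H2O 1:1, 23 °C
Reagents that add atoms: N-methylmorpholine N-oxide, C[N+]1([O-])CCOCC1; water, O
Why: Catalytic cis-dihydroxylation of the enone alkene (citric acid speeds turnover with electron-poor alkenes). The osmium reagent should add to the face opposite the C15 methyl on the adjacent quaternary C1, which sets both C9 and C10 trans to C15.

Step 10
Reactants: 16 (1S,4R,5R,9S,10S)-4,9,10-trihydroxy-4-isopropyl-1-methylbicyclo[5.3.0]decan-8-one; 17 2,2-dimethoxypropane
Product: 18 (1S,4R,5R,9S,10S)-4-hydroxy-4-isopropyl-9,10-(isopropylidenedioxy)-1-methylbicyclo[5.3.0]decan-8-one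
Conditions: PPTS (10 mol %), acetone, 23 °C
Reagents that add atoms: 2,2-dimethoxypropane, COC(C)(C)OC
Why: Acetal exchange selective for the cis-1,2-diol; the tertiary alcohol does not react. The cis-fused dioxolane also locks the configuration of C9 next to the ketone.

Step 11
Reactants: 18 (1S,4R,5R,9S,10S)-4-hydroxy-4-isopropyl-9,10-(isopropylidenedioxy)-1-methylbicyclo[5.3.0]decan-8-one
Product: 21 (1S,4R,5R,9S,10S)-4-hydroxy-4-isopropyl-9,10-(isopropylidenedioxy)-1-methylbicyclo[5.3.0]dec-6-en-8-one, via bis-silylated dienol ether 19 (not isolated), via silylated enone 20 (not isolated)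
Conditions: LDA (2.5 equiv), TMSCl (3 equiv), THF, −78 °C; Pd(OAc)2 (1.1 equiv), MeCN, 23 °C; citric acid, MeOH, 0 °C
Reagents that add atoms: none
Why: Saegusa–Ito desaturation. Kinetic deprotonation should occur at the C7 methylene and not at the alkoxy-bearing C9, the tertiary alkoxide is silylated in passing, and the palladium enolate eliminates toward C6; mild acid then removes the tertiary trimethylsilyl ether. C5 is not part of the enolate and keeps its configuration.

Step 12
Reactants: 21 (1S,4R,5R,9S,10S)-4-hydroxy-4-isopropyl-9,10-(isopropylidenedioxy)-1-methylbicyclo[5.3.0]dec-6-en-8-one; 22 bis(pinacolato)diboron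
Product: 24 (1S,4R,5S,6S,9S,10S)-4,6-dihydroxy-4-isopropyl-9,10-(isopropylidenedioxy)-1-methylbicyclo[5.3.0]decan-8-one, via C6 pinacol boronate 23 (not isolated)
Conditions: CuCl (5 mol %), DPEphos (5 mol %), NaOtBu (8 mol %), MeOH (2 equiv), THF, 23 °C; then NaBO3·4H2O, THF/H2O, 23 °C
Reagents that add atoms: sodium perborate (NaBO3·4H2O, hydrate water not shown), [Na+].[Na+].O[B-]1(O)OO[B-](O)(O)OO1
Why: Copper-catalysed conjugate borylation of the only enone, with protonation at the C7 methylene, followed by oxidation of the C–B bond with retention. The bulky boryl-copper species should add to C6 on the face of H5, away from the axial C15 methyl (1,3 to C6) and from the C4 hydroxyl, giving the C6 oxygen cis to H5. Perborate is chosen because it is mild enough to spare the β-hydroxy ketone.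

Step 13
Reactants: 24 (1S,4R,5S,6S,9S,10S)-4,6-dihydroxy-4-isopropyl-9,10-(isopropylidenedioxy)-1-methylbicyclo[5.3.0]decan-8-one; 25 isovaleryl chloride
Product: 26 (1S,4R,5S,6S,9S,10S)-4-hydroxy-4-isopropyl-9,10-(isopropylidenedioxy)-1-methyl-8-oxobicyclo[5.3.0]decan-6-yl 3-methylbutanoate
Conditions: pyridine, CH2Cl2, 0 °C
Reagents that add atoms: isovaleryl chloride, CC(C)CC(Cl)=O
Why: Acylation of the only secondary hydroxyl; the hindered tertiary alcohol does not react. A weak base at 0 °C is used so that the β-acyloxy ketone does not eliminate.

Step 14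
Reactants: 26 (1S,4R,5S,6S,9S,10S)-4-hydroxy-4-isopropyl-9,10-(isopropylidenedioxy)-1-methyl-8-oxobicyclo[5.3.0]decan-6-yl 3-methylbutanoate; 27 dibromomethane
Product: 28 (1S,4R,5S,6S,9R,10S)-4-hydroxy-4-isopropyl-9,10-(isopropylidenedioxy)-1-methyl-8-methylidenebicyclo[5.3.0]decan-6-yl 3-methylbutanoate
Conditions: Zn, TiCl4, THF/CH2Cl2, 0 → 23 °C (Lombardo reagent, preformed)
Reagents that add atoms: dibromomethane, BrCBr
Why: Lombardo methylenation is non-basic, so the β-acyloxy group and the α-alkoxy centre C9 should survive, and it methylenates ketones in the presence of esters. The C9 descriptor changes only because the priorities change.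

Step 15
Reactants: 28 (1S,4R,5S,6S,9R,10S)-4-hydroxy-4-isopropyl-9,10-(isopropylidenedioxy)-1-methyl-8-methylidenebicyclo[5.3.0]decan-6-yl 3-methylbutanoate
Product: 29 (1S,4R,5S,6S,9R,10S)-4,9,10-trihydroxy-4-isopropyl-1-methyl-8-methylidenebicyclo[5.3.0]decan-6-yl 3-methylbutanoate
Conditions: AcOH/THF/H2O (3:1:1), 40 °C
Reagents that add atoms: none
Why: Mild acidic hydrolysis of the acetonide; the ester, the tertiary alcohol and the allylic C9–O bond should tolerate dilute acetic acid. The diol is freed before the epoxide exists, so the epoxide never meets acid.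

Step 16
Reactants: 29 (1S,4R,5S,6S,9R,10S)-4,9,10-trihydroxy-4-isopropyl-1-methyl-8-methylidenebicyclo[5.3.0]decan-6-yl 3-methylbutanoate
Product: 30 (1S,4R,5S,6S,8S,9S,10S)-8,14-epoxy-4,9,10-trihydroxydaucan-6-yl 3-methylbutanoate
Conditions: VO(acac)2 (5 mol %), tBuOOH (1.5 equiv, in decane), CH2Cl2, 0 °C
Reagents that add atoms: tert-butyl hydroperoxide, CC(C)(C)OO
Why: Hydroxyl-directed epoxidation. The vanadium alkoxide of the allylic C9 hydroxyl should deliver oxygen to the face of C8=C14 on which that hydroxyl sits (the homoallylic C10 hydroxyl is on the same face), so the epoxide oxygen ends cis to the C9 hydroxyl; the neutral conditions spare the epoxy diol and the ester.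

## Compound list

1 | cyclohex-2-en-1-one | O=C1C=CCCC1 | starting material
2 | 1,2-bis(trimethylsilyloxy)ethane | C[Si](C)(C)OCCO[Si](C)(C)C | starting material
3 | 1,4-dioxaspiro[4.5]dec-6-ene | C1=CC2(CCC1)OCCO2 | intermediate
4 | 1,2-bis(trimethylsilyloxy)cyclobutene | C[Si](C)(C)OC1=C(O[Si](C)(C)C)CC1 | starting material
5 | 2-(trimethylsilyloxy)-2-[1-(2-trimethylsilyloxyethoxy)cyclohex-2-en-1-yl]cyclobutan-1-one (diastereomer mixture, not isolated) | O=C1CCC1(O[Si](C)(C)C)C1(OCCO[Si](C)(C)C)C=CCCC1 | intermediate
6 | spiro[4.5]dec-6-ene-1,4-dione | O=C1CCC(=O)C12CCCC=C2 | intermediate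
7 | (4S,5R)-4-hydroxyspiro[4.5]dec-6-en-1-one | O=C1CC[C@H](O)[C@]12CCCC=C2 | intermediate
8 | tert-butyldimethylsilyl trifluoromethanesulfonate | CC(C)(C)[Si](C)(C)OS(=O)(=O)C(F)(F)F | starting material
9 | (4S,5R)-4-(tert-butyldimethylsilyloxy)spiro[4.5]dec-6-en-1-one | O=C1CC[C@H](O[Si](C)(C)C(C)(C)C)[C@]12CCCC=C2 | intermediate
10 | methylmagnesium bromide | C[Mg]Br | starting material
11 | (1R,4S,5R)-4-(tert-butyldimethylsilyloxy)-1-methylspiro[4.5]dec-6-en-1-ol | C[C@@]1(O)CC[C@H](O[Si](C)(C)C(C)(C)C)[C@]12CCCC=C2 | intermediate
12 | (1R,5R)-1-methylbicyclo[5.3.0]dec-9-en-4-one, trans-fused | C1CCC=C[C@@]2(C)CCC(=O)[C@H]12 | intermediate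
13 | isopropylmagnesium chloride | CC(C)[Mg]Cl | starting material
14 | (1R,4R,5R)-4-isopropyl-1-methylbicyclo[5.3.0]dec-9-en-4-ol | C1CCC=C[C@@]2(C)CC[C@@](O)(C(C)C)[C@H]12 | intermediate
15 | (1R,4R,5R)-4-hydroxy-4-isopropyl-1-methylbicyclo[5.3.0]dec-9-en-8-one | C1CC(=O)C=C[C@@]2(C)CC[C@@](O)(C(C)C)[C@H]12 | intermediate
16 | (1S,4R,5R,9S,10S)-4,9,10-trihydroxy-4-isopropyl-1-methylbicyclo[5.3.0]decan-8-one | C1CC(=O)[C@@H](O)[C@@H](O)[C@@]2(C)CC[C@@](O)(C(C)C)[C@H]12 | intermediate
17 | 2,2-dimethoxypropane | COC(C)(C)OC | starting material
18 | (1S,4R,5R,9S,10S)-4-hydroxy-4-isopropyl-9,10-(isopropylidenedioxy)-1-methylbicyclo[5.3.0]decan-8-one | C1CC(=O)[C@H]3OC(C)(C)O[C@H]3[C@@]2(C)CC[C@@](O)(C(C)C)[C@H]12 | intermediate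
19 | 4,8-bis(trimethylsilyloxy)-7-ene derived from 18 (C7=C8 silyl enol ether, C4 trimethylsilyl ether; not isolated) | C1C=C(O[Si](C)(C)C)[C@H]3OC(C)(C)O[C@H]3[C@@]2(C)CC[C@@](O[Si](C)(C)C)(C(C)C)[C@H]12 | intermediate
20 | C4 trimethylsilyl ether of 21 (not isolated) | C1=CC(=O)[C@H]3OC(C)(C)O[C@H]3[C@@]2(C)CC[C@@](O[Si](C)(C)C)(C(C)C)[C@H]12 | intermediate
21 | (1S,4R,5R,9S,10S)-4-hydroxy-4-isopropyl-9,10-(isopropylidenedioxy)-1-methylbicyclo[5.3.0]dec-6-en-8-one | C1=CC(=O)[C@H]3OC(C)(C)O[C@H]3[C@@]2(C)CC[C@@](O)(C(C)C)[C@H]12 | intermediate
22 | bis(pinacolato)diboron | CC1(C)OB(OC1(C)C)B1OC(C)(C)C(C)(C)O1 | starting material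
23 | C6 pinacol boronate of 24 (boron in place of the C6 hydroxyl, cis to H5; not isolated) | CC1(C)OB(OC1(C)C)[C@H]4CC(=O)[C@H]3OC(C)(C)O[C@H]3[C@@]2(C)CC[C@@](O)(C(C)C)[C@H]42 | intermediate
24 | (1S,4R,5S,6S,9S,10S)-4,6-dihydroxy-4-isopropyl-9,10-(isopropylidenedioxy)-1-methylbicyclo[5.3.0]decan-8-one | O[C@H]1CC(=O)[C@H]3OC(C)(C)O[C@H]3[C@@]2(C)CC[C@@](O)(C(C)C)[C@H]12 | intermediate
25 | isovaleryl chloride | CC(C)CC(Cl)=O | starting material
26 | (1S,4R,5S,6S,9S,10S)-4-hydroxy-4-isopropyl-9,10-(isopropylidenedioxy)-1-methyl-8-oxobicyclo[5.3.0]decan-6-yl 3-methylbutanoate | CC(C)CC(=O)O[C@H]1CC(=O)[C@H]3OC(C)(C)O[C@H]3[C@@]2(C)CC[C@@](O)(C(C)C)[C@H]12 | intermediate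
27 | dibromomethane | BrCBr | starting material
28 | (1S,4R,5S,6S,9R,10S)-4-hydroxy-4-isopropyl-9,10-(isopropylidenedioxy)-1-methyl-8-methylidenebicyclo[5.3.0]decan-6-yl 3-methylbutanoate | CC(C)CC(=O)O[C@H]1CC(=C)[C@H]3OC(C)(C)O[C@H]3[C@@]2(C)CC[C@@](O)(C(C)C)[C@H]12 | intermediate
29 | (1S,4R,5S,6S,9R,10S)-4,9,10-trihydroxy-4-isopropyl-1-methyl-8-methylidenebicyclo[5.3.0]decan-6-yl 3-methylbutanoate | CC(C)CC(=O)O[C@H]1CC(=C)[C@@H](O)[C@@H](O)[C@@]2(C)CC[C@@](O)(C(C)C)[C@H]12 | intermediate
30 | (1S,4R,5S,6S,8S,9S,10S)-8,14-epoxy-4,9,10-trihydroxydaucan-6-yl 3-methylbutanoate | CC(C)CC(=O)O[C@H]1C[C@]2(CO2)[C@@H](O)[C@@H](O)[C@@]2(C)CC[C@@](O)(C(C)C)[C@H]12 | target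

## Step count and least certain steps

Total: 16 steps. Longest linear sequence: 16 steps (the route is fully linear from 1).

**Step 6 (key step).** Three processes could divert it. The C1 cation could lose a proton to an alkene before anything migrates. The saturated arm C6 could migrate in place of the alkenyl carbon, because that shift leaves an allyl cation. The C5 cation could lose a proton to the silyl enol ether instead of accepting hydride, which would give up the control of C5.

The fallback uses only known chemistry and builds 12 without a cationic rearrangement, by conjugate methylation, enolate alkylation and ring-closing metathesis. It sets out from silyl triflate 8, which silylates commercial 3-(hydroxymethyl)cyclopent-2-en-1-one F1 (2,6-lutidine, CH2Cl2) to the silyloxymethyl enone F2. Copper-catalysed asymmetric conjugate addition of AlMe3 (Cu(OTf)2, chiral phosphoramidite ligand, Et2O, −30 °C) with trapping of the aluminium enolate by Ac2O should give the enol acetate F3 with the quaternary centre in place. MeLi (2 equiv) regenerates the lithium enolate, which is alkylated by pent-4-en-1-yl trifluoromethanesulfonate F4 on the face away from the silyloxymethyl group to give the pentenyl ketone F5. TBAF frees the primary alcohol F6, Dess–Martin periodinane gives the non-enolisable keto aldehyde F7, and Ph3P=CH2 (1 equiv, −78 °C) methylenates the aldehyde selectively to the vinyl ketone F8. The second-generation Grubbs catalyst then closes the cycloheptene, and the fallback comes back to the route at 12.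

**Step 3.** The catalyst controls the carbinol configuration but not which ring face is attacked. Poor facial discrimination between the alkenyl and the CH2 arm would give a mixture of spiro epimers, and over-reduction to the diol is possible.

The fallback separates the two tasks. It sets out from 6: a bulky achiral hydride (LiAlH(OtBu)3, THF, −78 °C) is used to maximise the steric preference for attack past the alkenyl arm, giving racemic (4S*,5R*)-4-hydroxyspiro[4.5]dec-6-en-1-one F9. Burkholderia cepacia lipase with vinyl acetate in MTBE should then acetylate the (4R) enantiomer to (4R,5S)-4-acetoxyspiro[4.5]dec-6-en-1-one F10 and leave the (4S,5R) alcohol, which is separated. The fallback comes back at 7.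

**Step 12.** Facial selectivity at C6 could be poor if stereoelectronic attack anti to H5 competes with the steric preference away from C15. The β-hydroxy ketone could also eliminate or undergo retro-aldol cleavage during the basic oxidative work-up.

The fallback delivers the oxygen by a hydroxyl-directed epoxidation instead of by boron. It sets out from 21. Luche reduction (NaBH4, CeCl3·7H2O, MeOH, −78 °C), with hydride entering opposite the acetonide, should give the allylic alcohol (8R)-4,8-dihydroxy-4-isopropyl-9,10-(isopropylidenedioxy)-1-methylbicyclo[5.3.0]dec-6-ene F11. VO(acac)2 and tBuOOH then deliver oxygen to the face of the C8 hydroxyl to give the 6,7-epoxy alcohol F12. Dess–Martin periodinane oxidises the secondary alcohol to the 6,7-epoxy-8-ketone F13. SmI2 (THF/MeOH, −90 °C) cleaves the C7–O bond next to the carbonyl, and the fallback comes back at 24.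

**Step 16.** Oxygen delivery could leak to the other face if the allylic hydroxyl lies close to the alkene plane, and the Lewis acidic vanadium centre could open or rearrange the epoxy diol.

The fallback replaces substrate direction by reagent control. It sets out from 29: titanium–tartrate epoxidation (Ti(OiPr)4, diethyl tartrate, tBuOOH, 4 Å molecular sieves, CH2Cl2, −20 °C) is used with the tartrate enantiomer for which the (9R) allylic alcohol is the matched, fast-reacting case. It comes back at 30 and passes through no new compound.

## Further compounds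

F1 | step 6 | 3-(hydroxymethyl)cyclopent-2-en-1-one | O=C1C=C(CO)CC1
F2 | step 6 | 3-[(tert-butyldimethylsilyloxy)methyl]cyclopent-2-en-1-one | O=C1C=C(CO[Si](C)(C)C(C)(C)C)CC1
F3 | step 6 | 3-[(tert-butyldimethylsilyloxy)methyl]-3-methylcyclopent-1-en-1-yl acetate (quaternary centre as in 12) | CC(=O)OC1=C[C@@](C)(CO[Si](C)(C)C(C)(C)C)CC1
F4 | step 6 | pent-4-en-1-yl trifluoromethanesulfonate | C=CCCCOS(=O)(=O)C(F)(F)F
F5 | step 6 | 3-[(tert-butyldimethylsilyloxy)methyl]-3-methyl-2-(pent-4-en-1-yl)cyclopentan-1-one (pentenyl cis to methyl) | C=CCCC[C@@H]1[C@@](C)(CO[Si](C)(C)C(C)(C)C)CCC1=O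
F6 | step 6 | 3-(hydroxymethyl)-3-methyl-2-(pent-4-en-1-yl)cyclopentan-1-one (pentenyl cis to methyl) | C=CCCC[C@@H]1[C@@](C)(CO)CCC1=O
F7 | step 6 | 1-methyl-3-oxo-2-(pent-4-en-1-yl)cyclopentane-1-carbaldehyde (pentenyl cis to methyl) | C=CCCC[C@@H]1[C@@](C)(C=O)CCC1=O
F8 | step 6 | 3-ethenyl-3-methyl-2-(pent-4-en-1-yl)cyclopentan-1-one (pentenyl trans to ethenyl) | C=CCCC[C@@H]1[C@@](C)(C=C)CCC1=O
F9 | step 3 | racemic (4S*,5R*)-4-hydroxyspiro[4.5]dec-6-en-1-one (both enantiomers shown) | O=C1CC[C@H](O)[C@]12CCCC=C2.O=C1CC[C@@H](O)[C@@]12CCCC=C2
F10 | step 3 | (4R,5S)-4-acetoxyspiro[4.5]dec-6-en-1-one | O=C1CC[C@@H](OC(C)=O)[C@@]12CCCC=C2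
F11 | step 12 | (1S,4R,5R,8R,9R,10S)-4,8-dihydroxy-4-isopropyl-9,10-(isopropylidenedioxy)-1-methylbicyclo[5.3.0]dec-6-ene (C8 hydroxyl cis to the acetonide) | C1=C[C@@H](O)[C@H]3OC(C)(C)O[C@H]3[C@@]2(C)CC[C@@](O)(C(C)C)[C@H]12
F12 | step 12 | 6,7-epoxide of F11 (epoxide oxygen cis to the C8 hydroxyl and to H5) | [C@@H]14O[C@H]4[C@@H](O)[C@H]3OC(C)(C)O[C@H]3[C@@]2(C)CC[C@@](O)(C(C)C)[C@H]12
F13 | step 12 | 6,7-epoxy-4-hydroxy-4-isopropyl-9,10-(isopropylidenedioxy)-1-methylbicyclo[5.3.0]decan-8-one (epoxide oxygen cis to H5) | [C@@H]14O[C@H]4C(=O)[C@H]3OC(C)(C)O[C@H]3[C@@]2(C)CC[C@@](O)(C(C)C)[C@H]12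
F0 | step 16 | none | none
A1 | alternative 1 | ethyl 2-bromo-3,7-dimethyl-6-oxo-3-[(E)-prop-1-enyl]octanoate | CCOC(=O)C(Br)[C@@](C)(/C=C/C)CCC(=O)C(C)C
A2 | alternative 1 | ethyl 2-hydroxy-2-isopropyl-5-methyl-5-[(E)-prop-1-enyl]cyclopentane-1-carboxylate | CCOC(=O)[C@H]1[C@](O)(C(C)C)CC[C@]1(C)/C=C/C
A3 | alternative 2 | 2-diazo-5-(2,4-dimethoxyphenyl)pentan-3-one | CC(=[N+]=[N-])C(=O)CCc1ccc(OC)cc1OC
A4 | alternative 2 | 6,8-dimethoxy-1-methylbicyclo[5.3.0]deca-5,7,9-trien-2-one (daucane numbering) | COC1C=C(OC)C=C[C@@]2(C)C(=O)CCC2=1
A5 | alternative 3 | 3-[(tert-butyldimethylsilyloxy)methyl]cyclopent-2-en-1-one | O=C1C=C(CO[Si](C)(C)C(C)(C)C)CC1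
A6 | alternative 3 | 3-iodobut-3-enal | C=C(I)CC=O
A7 | alternative 3 | 3-[(tert-butyldimethylsilyloxy)methyl]-2-(1-hydroxy-3-iodobut-3-enyl)-3-methylcyclopentan-1-one (2,3-trans aldol adduct) | C=C(I)C[C@H](O)[C@H]1C(=O)CC[C@]1(C)CO[Si](C)(C)C(C)(C)C
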